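Assumption: the target is taken as the drawn keto–enol tautomer, whose only stereocentre (C4a, chromene numbering) is R; fod = 6,6,7,7,8,8,8-heptafluoro-2,2-dimethyloctane-3,5-dionate.

## Retrosynthetic overview

- Target ⇒ twofold olefin cross-metathesis (crotyl → prenyl) of the 4a,8-bis[(E)-but-2-enyl] dienone.
- Quaternary C4a–CH2 bond ⇒ dearomative aromatic Claisen ([3,3]) of a chromenyl 5-O-[(R)-but-3-en-2-yl] ether. The C–O stereocentre, bought as (S)-but-3-en-2-ol and inverted on etherification, is relayed to C4a and later erased. The sister ether at O7 delivers the C8 chain by an ordinary ortho-Claisen.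
- Pyran ring ⇒ 6-endo hydroarylation of a 4-O-(1,1-dimethylpropargyl) ether; both chiral ethers ⇒ double Mitsunobu on the symmetric 2,6-diol ⇒ phlorisobutyrophenone + 3-chloro-3-methylbut-1-yne.
- Ring order: carbocycle bought as the arene → pyran ring closed onto it → carbocycle dearomatised in the key Claisen step.

## Route

Step 1
Reactants: 1 phlorisobutyrophenone (2-methyl-1-(2,4,6-trihydroxyphenyl)propan-1-one); 2 3-chloro-3-methylbut-1-yne
Product: 3 1-[2,6-dihydroxy-4-(2-methylbut-3-yn-2-yloxy)phenyl]-2-methylpropan-1-one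
Conditions: 2 (1.2 equiv), K2CO3 (1.5 equiv), KI (cat.), acetone, 56 °C
Reagents that add atoms: none
Why: Williamson-type O-alkylation by the tertiary propargylic chloride: the para hydroxyl is the most acidic and the only one not hydrogen-bonded to the ketone, so it is etherified selectively.

Step 2
Reactants: 3 1-[2,6-dihydroxy-4-(2-methylbut-3-yn-2-yloxy)phenyl]-2-methylpropan-1-one; 4 (S)-but-3-en-2-ol
Product: 6 1-{2,6-bis[(R)-but-3-en-2-yloxy]-4-(2-methylbut-3-yn-2-yloxy)phenyl}-2-methylpropan-1-one, via mono-ether 5 (not isolated)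
Conditions: 4 (3 equiv), PPh3 (3 equiv), DIAD (3 equiv), THF, 0 → 40 °C
Reagents that add atoms: none
Why: Double Mitsunobu etherification of the two equivalent chelated phenols (so only one bis-ether can form), each an SN2 displacement at the carbinol carbon that inverts (S)-4 to the (R)-configured ether.

Step 3
Reactants: 6 1-{2,6-bis[(R)-but-3-en-2-yloxy]-4-(2-methylbut-3-yn-2-yloxy)phenyl}-2-methylpropan-1-one
Product: 7 1-{5,7-bis[(R)-but-3-en-2-yloxy]-2,2-dimethyl-2H-chromen-6-yl}-2-methylpropan-1-one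
Conditions: Ph3PAuNTf2 (2 mol %), CH2Cl2, 25 °C
Reagents that add atoms: none
Why: Gold-catalysed 6-endo-dig intramolecular hydroarylation of the aryl propargyl ether (Friedel–Crafts-type alkenylation) at C3, which is equivalent to C5 and activated by three oxygens, so the ether oxygen para to the ketone necessarily becomes the pyran oxygen; the two C–O stereocentres are not involved.

Step 4
Reactants: 7 1-{5,7-bis[(R)-but-3-en-2-yloxy]-2,2-dimethyl-2H-chromen-6-yl}-2-methylpropan-1-one
Product: 9 (4aR)-4a,8-bis[(E)-but-2-enyl]-7-hydroxy-2,2-dimethyl-6-(2-methylpropanoyl)-2H-chromen-5(4aH)-one, via mono-Claisen phenol 8 (not isolated)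
Conditions: Eu(fod)3 (10 mol %), PhMe, 90 °C
Reagents that add atoms: none
Why: Two Lewis-acid-accelerated aromatic Claisen ([3,3]-sigmatropic) rearrangements: the O7 ether shifts to the free C8 and re-aromatises to 8, then the O5 ether shifts to the substituted C4a, where the dienone cannot re-aromatise and is held as the hydrogen-bonded β-triketone enol; in the chair transition state with the methyl group pseudo-equatorial the (R)-configured C–O centre delivers the allyl terminus to one face of C4a only, which sets 4aR together with the (E)-olefin.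

Step 5
Reactants: 9 (4aR)-4a,8-bis[(E)-but-2-enyl]-7-hydroxy-2,2-dimethyl-6-(2-methylpropanoyl)-2H-chromen-5(4aH)-one; 10 2-methylbut-2-ene
Product: 11 (4aR)-7-hydroxy-2,2-dimethyl-4a,8-bis(3-methylbut-2-enyl)-6-(2-methylpropanoyl)-2H-chromen-5(4aH)-one
Conditions: second-generation Grubbs catalyst (5–10 mol %), 10 (excess, co-solvent), CH2Cl2, 40 °C
Reagents that add atoms: none
Why: Double olefin cross-metathesis in which the ruthenium alkylidene exchanges the =CHCH3 end of each disubstituted crotyl olefin for =CMe2 from excess 10, while the trisubstituted prenyl olefins formed and the ring olefin flanked by two quaternary carbons are inert and C4a is not touched.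

## Compound list

1 | phlorisobutyrophenone, 2-methyl-1-(2,4,6-trihydroxyphenyl)propan-1-one | CC(C)C(=O)c1c(O)cc(O)cc1O | starting material
2 | 3-chloro-3-methylbut-1-yne | CC(C)(Cl)C#C | starting material
3 | 1-[2,6-dihydroxy-4-(2-methylbut-3-yn-2-yloxy)phenyl]-2-methylpropan-1-one | CC(C)C(=O)c1c(O)cc(OC(C)(C)C#C)cc1O | intermediate
4 | (S)-but-3-en-2-ol | C[C@H](O)C=C | starting material
5 | 1-{2-[(R)-but-3-en-2-yloxy]-6-hydroxy-4-(2-methylbut-3-yn-2-yloxy)phenyl}-2-methylpropan-1-one (mono-ether) | CC(C)C(=O)c1c(O)cc(OC(C)(C)C#C)cc1O[C@H](C)C=C | intermediate (not isolated)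
6 | 1-{2,6-bis[(R)-but-3-en-2-yloxy]-4-(2-methylbut-3-yn-2-yloxy)phenyl}-2-methylpropan-1-one | CC(C)C(=O)c1c(O[C@H](C)C=C)cc(OC(C)(C)C#C)cc1O[C@H](C)C=C | intermediate
7 | 1-{5,7-bis[(R)-but-3-en-2-yloxy]-2,2-dimethyl-2H-chromen-6-yl}-2-methylpropan-1-one | CC(C)C(=O)c1c(O[C@H](C)C=C)cc2OC(C)(C)C=Cc2c1O[C@H](C)C=C | intermediate
8 | 1-{5-[(R)-but-3-en-2-yloxy]-8-[(E)-but-2-enyl]-7-hydroxy-2,2-dimethyl-2H-chromen-6-yl}-2-methylpropan-1-one (mono-Claisen phenol) | CC(C)C(=O)c1c(O)c(C/C=C/C)c2OC(C)(C)C=Cc2c1O[C@H](C)C=C | intermediate (not isolated)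
9 | (4aR)-4a,8-bis[(E)-but-2-enyl]-7-hydroxy-2,2-dimethyl-6-(2-methylpropanoyl)-2H-chromen-5(4aH)-one | C/C=C/CC1=C2OC(C)(C)C=C[C@@]2(C/C=C/C)C(=O)C(C(=O)C(C)C)=C1O | intermediate
10 | 2-methylbut-2-ene | CC=C(C)C | starting material
11 | (4aR)-7-hydroxy-2,2-dimethyl-4a,8-bis(3-methylbut-2-enyl)-6-(2-methylpropanoyl)-2H-chromen-5(4aH)-one | CC(C)=CCC1=C2OC(C)(C)C=C[C@@]2(CC=C(C)C)C(=O)C(C(=O)C(C)C)=C1O | target

## Totals and risks

Total step count: 5. Longest linear sequence: 5 (1 → 3 → 6 → 7 → 9 → 11).

The three steps most likely to fail: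

**Step 4 (double Claisen).** The O5 ether could travel through C4a on to the still-free C8 (para-Claisen) before the O7 ether has blocked that position. The dearomative shift could also be followed by a Cope shift or by loss of butadiene. The enantiomeric purity of 11 is only as good as the preference for the pseudo-equatorial chair. The fallback sets out from 3 and comes back at 8, now isolated with C8 already blocked, which is then rearranged to 9 under the step 4 conditions. In it, 3 is etherified with one equivalent of 4 (PPh3, DIAD) to give 5 as an isolated compound. Eu(fod)3 (CHCl3, 50 °C) then rearranges only this carbonyl-chelated allyl ether to 1-{3-[(E)-but-2-enyl]-2,6-dihydroxy-4-(2-methylbut-3-yn-2-yloxy)phenyl}-2-methylpropan-1-one F6. A second Mitsunobu reaction with 4 takes the less hindered hydroxyl (next to ring H, not next to the crotyl group) and gives 1-{6-[(R)-but-3-en-2-yloxy]-3-[(E)-but-2-enyl]-2-hydroxy-4-(2-methylbut-3-yn-2-yloxy)phenyl}-2-methylpropan-1-one F7. Ph3PAuNTf2 then closes the pyran at the only free ortho carbon to give 8. Independently of this, isomers of 9 carrying a (Z)-4a-crotyl group, which arise from the axial-methyl chair and have the 4aS centre, can be removed on AgNO3-impregnated silica before the metathesis erases that label.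

**Step 2 (double Mitsunobu).** The second, strongly chelated phenol may react sluggishly, and a secondary allylic alcohol can give some SN2′ ether or diene. The fallback sets out from 3 and comes back at 7. 3 is cyclised first (Ph3PAuNTf2, CH2Cl2) to the chromene diol 1-(5,7-dihydroxy-2,2-dimethyl-2H-chromen-6-yl)-2-methylpropan-1-one F1. Both phenoxides (Cs2CO3, DMF, 40 °C) are then alkylated by SN2 with inversion, using (S)-but-3-yn-2-yl 4-methylbenzenesulfonate F2 (from (S)-but-3-yn-2-ol, TsCl, KOH, Et2O). This gives 1-{5,7-bis[(R)-but-3-yn-2-yloxy]-2,2-dimethyl-2H-chromen-6-yl}-2-methylpropan-1-one F3. Semi-hydrogenation of both terminal alkynes (H2, Pd/CaCO3 poisoned with Pb(OAc)2, quinoline, EtOAc) gives 7.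

**Step 3 (gold-catalysed ring closure).** The cationic gold catalyst may ionise the tertiary propargylic ether or engage the two terminal olefins. The fallback sets out from 6 and comes back at 7, and replaces the metal by a purely thermal pericyclic cascade (o-xylene, 130 °C). Propargyl Claisen rearrangement and enolisation give the allenylphenol 1-{2,6-bis[(R)-but-3-en-2-yloxy]-4-hydroxy-3-(3-methylbuta-1,2-dienyl)phenyl}-2-methylpropan-1-one F4. A [1,5]-hydrogen shift gives the ortho-quinone methide 3,5-bis[(R)-but-3-en-2-yloxy]-4-(2-methylpropanoyl)-6-(3-methylbut-2-enylidene)cyclohexa-2,4-dien-1-one F5. Oxa-6π electrocyclisation then closes the pyran to 7. Only one hydroxyl is free, so the regiochemistry stays fixed. The allyl ethers begin to rearrange at the same temperature, which is tolerable because 7 lies on the way to 9.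

## Further compounds

F1 | step 2 | 1-(5,7-dihydroxy-2,2-dimethyl-2H-chromen-6-yl)-2-methylpropan-1-one | CC(C)C(=O)c1c(O)cc2OC(C)(C)C=Cc2c1O
F2 | step 2 | (S)-but-3-yn-2-yl 4-methylbenzenesulfonate | C[C@H](OS(=O)(=O)c1ccc(C)cc1)C#C
F3 | step 2 | 1-{5,7-bis[(R)-but-3-yn-2-yloxy]-2,2-dimethyl-2H-chromen-6-yl}-2-methylpropan-1-one | CC(C)C(=O)c1c(O[C@H](C)C#C)cc2OC(C)(C)C=Cc2c1O[C@H](C)C#C
F4 | step 3 | 1-{2,6-bis[(R)-but-3-en-2-yloxy]-4-hydroxy-3-(3-methylbuta-1,2-dienyl)phenyl}-2-methylpropan-1-one | CC(C)C(=O)c1c(O[C@H](C)C=C)cc(O)c(C=C=C(C)C)c1O[C@H](C)C=C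
F5 | step 3 | 3,5-bis[(R)-but-3-en-2-yloxy]-4-(2-methylpropanoyl)-6-(3-methylbut-2-enylidene)cyclohexa-2,4-dien-1-one | O=C1C=C(O[C@H](C)C=C)C(C(=O)C(C)C)=C(O[C@H](C)C=C)/C1=C/C=C(C)C
F6 | step 4 | 1-{3-[(E)-but-2-enyl]-2,6-dihydroxy-4-(2-methylbut-3-yn-2-yloxy)phenyl}-2-methylpropan-1-one | CC(C)C(=O)c1c(O)cc(OC(C)(C)C#C)c(C/C=C/C)c1O
F7 | step 4 | 1-{6-[(R)-but-3-en-2-yloxy]-3-[(E)-but-2-enyl]-2-hydroxy-4-(2-methylbut-3-yn-2-yloxy)phenyl}-2-methylpropan-1-one | CC(C)C(=O)c1c(O[C@H](C)C=C)cc(OC(C)(C)C#C)c(C/C=C/C)c1O
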